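The target is a bicyclo[3.3.1]nonane whose oxygenated quaternary bridgehead C1 sits between the C9 ketone and epoxide carbon C8. Ring B (C1–C9–C5–C6–C7–C8) can therefore begin as an achiral 2-alkoxycyclohexane-1,3-dione, and C2–C3–C4 of ring A as a 2-methylenepropane-1,3-diyl unit. One palladium-catalysed double allylation joins C1–C2 and then C4–C5 and closes ring A. A chiral diphosphine chooses between the two mirror-related carbonyl arms and so sets both bridgeheads. The precursors are 2-(benzyloxy)cyclohexane-1,3-dione and the bis(tert-butyl carbonate) of 2-methylenepropane-1,3-diol, which releases only non-nucleophilic base. The C3 methylene then masks a ketone while ring B is elaborated.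

Key step: step 4

Conventions: all names use the working locants C1 (O-bearing bridgehead), C2, C3 (N), C4 (carbinol), C5 (bridgehead CH), C6 (OMe), C7, C8, C9 (bridging C=O). Ring A is C1–C2–C3–C4–C5–C9 and ring B is C1–C8–C7–C6–C5–C9. Exo means on the convex face of a ring, syn to C9. Endo means pointing into the cleft between rings A and B.

In step 4 whichever antipode of the diphosphine gives the (1S,5R) bicyclic dione is taken; the sense of induction on this substrate class cannot be predicted with certainty.

Step 1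
Reactants: 1 cyclohexane-1,3-dione
Product: 2 2-diazocyclohexane-1,3-dione
Conditions: p-ABSA, Et3N, MeCN, 0 °C → rt
Reagents that add atoms: 4-acetamidobenzenesulfonyl azide (p-ABSA), CC(=O)Nc1ccc(cc1)S(=O)(=O)N=[N+]=[N-]
Why: Regitz diazo transfer: the amine-generated enolate of the 1,3-dione attacks the terminal nitrogen of the sulfonyl azide and the adduct collapses to the doubly stabilised diazo compound and the sulfonamide, with no stereocentre involved.

Step 2
Reactants: 2 2-diazocyclohexane-1,3-dione; 3 benzyl alcohol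
Product: 4 2-(benzyloxy)cyclohexane-1,3-dione (achiral; largely enolised)
Conditions: Rh2(OAc)4 (1 mol %), 3 (3 equiv), 1,2-dichloroethane, 70 °C
Reagents that add atoms: none
Why: Rhodium-carbenoid O–H insertion: loss of N2 gives an electrophilic acceptor/acceptor carbenoid that the alcohol oxygen captures (oxonium ylide, then proton shift) faster than Wolff rearrangement can occur, and the product stays achiral because it keeps the mirror plane through the alkoxy carbon.

Step 3
Reactants: 5 2-methylenepropane-1,3-diol
Product: 6 di-tert-butyl (2-methylenepropane-1,3-diyl) dicarbonate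
Conditions: Boc2O (2.4 equiv), Bu4NHSO4 (5 mol %), 30% aq NaOH, CH2Cl2, 0 °C → rt
Reagents that add atoms: di-tert-butyl dicarbonate, CC(C)(C)OC(=O)OC(=O)OC(C)(C)C
Why: Phase-transfer O-tert-butoxycarbonylation of two unhindered primary allylic alcohols; the tert-butyl carbonate is preferred to a methyl carbonate because its ionisation releases tert-butoxide, a stronger base that is too bulky to open a non-enolisable 1,3-diketone by retro-Claisen attack.

Step 4
Reactants: 4 2-(benzyloxy)cyclohexane-1,3-dione; 6 di-tert-butyl (2-methylenepropane-1,3-diyl) dicarbonate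
Product: 8 (1S,5R)-1-(benzyloxy)-3-methylenebicyclo[3.3.1]nonane-8,9-dione, via monoallylated dione 7 (not isolated)
Conditions: Pd2(dba)3·CHCl3 (2.5 mol %), trans-N,N′-(cyclohexane-1,2-diyl)bis[2-(diphenylphosphino)benzamide] (7.5 mol %; the ligand antipode that gives 8), 6 (1.2 equiv), THF (0.02 M), slow addition of 4 at 0 °C, then 40 °C
Reagents that add atoms: none
Why: Proposed new method: zerovalent palladium ionises one carbonate of 6 (CO2 and tert-butoxide leave), the base deprotonates the acidic C1–H of 4, and the soft enolate attacks the η3-allyl terminus through carbon to give achiral 7 (bond C1–C2), while any O-allyl enol ether is re-ionised and drained to the C-allyl product; a second ionisation then gives a tethered η3-allyl complex whose tert-butoxide counter-ion forms the α′ enolate, and its carbon C5 attacks terminus C4 anti to the metal (bond C4–C5). The closest known reaction type is the palladium-catalysed bicycloannulation (α,α′-annulation) of cyclic β-keto esters with 2-methylenepropane-1,3-diyl diesters, also practised with chiral ligands that differentiate the faces of a prochiral enolate; new here are the 2-alkoxy-1,3-dione substrate class and the choice between two enantiotopic carbonyl arms. Ring A is closed in a 6-(enolendo)-exo mode on the allyl terminus, as a three-carbon bridge across the 1,3-related ring-B atoms C1 and C5, with the C3 methylene left exocyclic. C1 turns stereogenic only in this second, irreversible C–C bond formation; since the C5 and C7 enolates interconvert through tert-butanol, the chiral pocket of the diphosphine decides which of them reaches the allyl terminus, and C5 follows from C1 by geometry because the short bridge can span the ring only in a cis-1,3-diaxial way. The step needs C- over O-allylation, cyclisation over capture of the second allyl complex by another molecule of 4, and an intact β-diketone: reversibility of O-allylation secures the first, slow addition of the far more acidic 4 at high dilution the second, and the fully substituted C1 (only C5 and C7 can enolise) together with non-nucleophilic tert-butoxide the third.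

Step 5
Reactants: 8 (1S,5R)-1-(benzyloxy)-3-methylenebicyclo[3.3.1]nonane-8,9-dione
Product: 10 1-(benzyloxy)-3-methylenebicyclo[3.3.1]non-6-ene-8,9-dione (C1 and C5 as in 8), via C8 trimethylsilyl enol ether 9 (not isolated)
Conditions: LiN(SiMe3)2, Me3SiCl, THF, −78 °C; solvent switch; Pd(OAc)2 (1.1 equiv), MeCN, rt
Reagents that add atoms: chlorotrimethylsilane, C[Si](C)(C)Cl (atoms found in 9 only)
Why: Saegusa–Ito oxidation: C7 is the only position of 8 that can be deprotonated (C1 is quaternary and a C5 enolate would be a bridgehead alkene), so the silyl enol ether forms regiospecifically, and divalent palladium then gives an oxa-allyl complex that loses the exo C6 hydrogen by β-hydride elimination without touching a stereocentre.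

Step 6
Reactants: 10 1-(benzyloxy)-3-methylenebicyclo[3.3.1]non-6-ene-8,9-dione
Product: 11 1-(benzyloxy)-6,7-exo-epoxy-3-methylenebicyclo[3.3.1]nonane-8,9-dione
Conditions: t-BuOOH (decane), DBU, CH2Cl2, 0 °C → rt
Reagents that add atoms: tert-butyl hydroperoxide, CC(C)(C)OO
Why: Weitz–Scheffer nucleophilic epoxidation: the peroxide anion adds to C6 of the enone along the axial trajectory on the convex exo face (the endo face looks at C3 and C4 of ring A) and the C7 enolate closes on oxygen, which sets C6 and C7 with both C–O bonds exo, while the isolated 1,1-disubstituted alkene is inert and the bulky anhydrous peroxide limits attack at the C9 carbonyl.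

Step 7
Reactants: 11 1-(benzyloxy)-6,7-exo-epoxy-3-methylenebicyclo[3.3.1]nonane-8,9-dione
Product: 13 1-(benzyloxy)-6-exo-hydroxy-3-methylenebicyclo[3.3.1]non-7-en-9-one, via C8 hydrazone 12 (not isolated)
Conditions: N2H4·H2O (2 equiv), AcOH (cat.), MeOH, 0 °C → rt, Ar; acetone quench
Reagents that add atoms: hydrazine, NN (atoms found in 12 only)
Why: Wharton transposition: hydrazine condenses with the inductively activated epoxy-ketone carbonyl C8, the hydrazone opens the epoxide to an allylic diazene and loss of N2 leaves the C7=C8 alkene and the C6 alcohol, whose C–O bond is never broken and so stays exo; the irreversible N2 loss drains any reversible condensation at the more crowded C9 ketone, and argon excludes diimide reduction of the alkenes.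

Step 8
Reactants: 13 1-(benzyloxy)-6-exo-hydroxy-3-methylenebicyclo[3.3.1]non-7-en-9-one
Product: 14 1-(benzyloxy)-6-exo-methoxy-3-methylenebicyclo[3.3.1]non-7-en-9-one
Conditions: Me3OBF4, 1,8-bis(dimethylamino)naphthalene, 4 Å MS, CH2Cl2, 0 °C → rt
Reagents that add atoms: trimethyloxonium tetrafluoroborate, C[O+](C)C.F[B-](F)(F)F
Why: O-Methylation with an oxonium salt under non-basic conditions (the amine only takes up HBF4), chosen because a free C6 alkoxide is β to the C9 ketone and could cleave C5–C6 by retro-aldol reaction; the C6 configuration is untouched and the methyl ether serves as its own protecting group from here on.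

Step 9
Reactants: 14 1-(benzyloxy)-6-exo-methoxy-3-methylenebicyclo[3.3.1]non-7-en-9-one
Product: 16 1-(benzyloxy)-6-exo-methoxybicyclo[3.3.1]non-7-ene-3,9-dione, via exo-face diol 15 (not isolated)
Conditions: K2OsO4·2H2O (2 mol %), NMO (1.1 equiv), acetone–H2O, 0 °C; then NaIO4, rt
Reagents that add atoms: N-methylmorpholine N-oxide, C[N+]1([O-])CCOCC1; water, O
Why: Upjohn dihydroxylation followed by periodate (Malaprade) glycol cleavage: with the co-oxidant limiting, osmium tetroxide selects the open, electron-richer exocyclic alkene over C7=C8, which is flanked by the two C–O-bearing carbons C6 and C1 and is both shielded and inductively deactivated, and the transient C3 stereocentre is erased in the cleavage.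

Step 10
Reactants: 16 1-(benzyloxy)-6-exo-methoxybicyclo[3.3.1]non-7-ene-3,9-dione
Product: 17 1-(benzyloxy)-4-exo-hydroxy-6-exo-methoxybicyclo[3.3.1]non-7-ene-3,9-dione
Conditions: NaN(SiMe3)2, THF, −78 °C; 2-(phenylsulfonyl)-3-phenyloxaziridine, −78 °C; AcOH, −78 °C
Reagents that add atoms: 2-(phenylsulfonyl)-3-phenyloxaziridine, O=S(=O)(c1ccccc1)N1OC1c1ccccc1
Why: Davis enolate hydroxylation: the bulky amide removes the exo (axial) C4 proton next to tertiary C5 in preference to the C2 protons, which are neopentylic and screened by the C1 benzyloxy group (the bias known from 3,3,5-trisubstituted cyclohexanones), C9 cannot enolise, and the oxaziridine delivers oxygen to the convex exo face of the enolate, which sets C4, while the cold acidic quench protects the aldolate-like C4 alkoxide from retro-aldol cleavage.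

Step 11
Reactants: 17 1-(benzyloxy)-4-exo-hydroxy-6-exo-methoxybicyclo[3.3.1]non-7-ene-3,9-dione
Product: 18 1,4-exo-bis(benzyloxy)-6-exo-methoxybicyclo[3.3.1]non-7-ene-3,9-dione
Conditions: BnOC(=NH)CCl3, TfOH (5 mol %), CH2Cl2–cyclohexane, 0 °C
Reagents that add atoms: benzyl 2,2,2-trichloroacetimidate, N=C(OCc1ccccc1)C(Cl)(Cl)Cl
Why: Acid-catalysed trichloroacetimidate O-benzylation, which needs no alkoxide and so avoids retro-aldol cleavage and epimerisation of the α-ketol; a benzyl ether is chosen because it is a poor neighbouring group for step 13 and leaves together with the C1 benzyl group in step 15.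

Step 12
Reactants: 18 1,4-exo-bis(benzyloxy)-6-exo-methoxybicyclo[3.3.1]non-7-ene-3,9-dione
Product: 19 1,4-exo-bis(benzyloxy)-3-endo-hydroxy-6-exo-methoxybicyclo[3.3.1]non-7-en-9-one
Conditions: NaBH4, MeOH–THF, −40 °C
Reagents that add atoms: none
Why: Substrate-controlled borohydride reduction: with ring A in its chair, hydride can reach C3 only from the convex exo side (the endo trajectory runs into C7 of ring B), which places the new hydroxyl endo and trans to the C4 benzyloxy group, while the C9 ketone is screened on its two faces by the exo C4 and exo C6 oxygen substituents and should survive at low temperature.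

Step 13
Reactants: 19 1,4-exo-bis(benzyloxy)-3-endo-hydroxy-6-exo-methoxybicyclo[3.3.1]non-7-en-9-one
Product: 21 3-exo-azido-1,4-exo-bis(benzyloxy)-6-exo-methoxybicyclo[3.3.1]non-7-en-9-one, via endo triflate 20 (not isolated)
Conditions: Tf2O, pyridine, CH2Cl2, −20 °C; cold aqueous wash and solvent switch; NaN3, DMF, 0 °C → rt
Reagents that add atoms: triflic anhydride, O=S(=O)(OS(=O)(=O)C(F)(F)F)C(F)(F)F (atoms found in 20 only); sodium azide (NaN3), [Na+].[N-]=[N+]=[N-]
Why: Triflation and SN2 displacement with Walden inversion: the endo leaving group is axial on chair ring A, so azide enters along the open exo trajectory and the C3–N bond ends exo and cis to C4–O, while the adjacent electron-withdrawing oxygen suppresses ionisation and the weakly basic nucleophile at low temperature restrains E2 loss of the anti C2 hydrogen.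

Step 14
Reactants: 21 3-exo-azido-1,4-exo-bis(benzyloxy)-6-exo-methoxybicyclo[3.3.1]non-7-en-9-one
Product: 22 3-exo-azido-1,4-exo-bis(benzyloxy)-7,8-exo-epoxy-6-exo-methoxybicyclo[3.3.1]nonan-9-one
Conditions: mCPBA, CH2Cl2, 0 °C → rt
Reagents that add atoms: 3-chloroperoxybenzoic acid, OOC(=O)c1cccc(Cl)c1
Why: Prilezhaev epoxidation: the endo C3–H of chair ring A lies over the concave face of C7=C8, so the peracid can approach only from the exo face, which sets C7 and C8 cis to the C6 methoxy group; the epoxide is introduced only now because the endo C3 hydroxyl of 19 would sit behind the C7–O bond of an exo epoxide and open it transannularly.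

Step 15
Reactants: 22 3-exo-azido-1,4-exo-bis(benzyloxy)-7,8-exo-epoxy-6-exo-methoxybicyclo[3.3.1]nonan-9-one
Product: 23 3-exo-amino-7,8-exo-epoxy-1,4-exo-dihydroxy-6-exo-methoxybicyclo[3.3.1]nonan-9-one
Conditions: H2 (1 atm), Pd(OH)2/C, EtOH, rt
Reagents that add atoms: none
Why: Catalytic hydrogenation and hydrogenolysis: one operation reduces the azide to the amine and cleaves both benzyl ethers, while the non-benzylic epoxide, the hindered ketone and the methyl ether are not substrates under these conditions and no stereocentre is touched.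

Step 16
Reactants: 23 3-exo-amino-7,8-exo-epoxy-1,4-exo-dihydroxy-6-exo-methoxybicyclo[3.3.1]nonan-9-one; 24 (E)-dodec-2-enoic acid
Product: 27 (E)-N-[(1S,3S,4R,5S,6S,7S,8S)-7,8-epoxy-1,4-dihydroxy-6-methoxy-9-oxobicyclo[3.3.1]nonan-3-yl]dodec-2-enamide (CNP0137540.1), via O-acylisourea 25 (not isolated), via benzotriazolyl ester 26 (not isolated)
Conditions: EDCI, HOBt, CH2Cl2–DMF, 0 °C → rt
Reagents that add atoms: EDCI, CCN=C=NCCCN(C)C (atoms found in 25 only); 1-hydroxybenzotriazole, On1nnc2ccccc12 (atoms found in 26 only)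
Why: Carbodiimide/HOBt amide coupling: the primary amine outcompetes the secondary and tertiary hydroxyl groups for the active ester, the neutral conditions spare the epoxide and the α-ketol, and the E alkene of the acid is not affected.

Compound list
1 | cyclohexane-1,3-dione | O=C1CCCC(=O)C1 | starting material
2 | 2-diazocyclohexane-1,3-dione | [N-]=[N+]=C1C(=O)CCCC1=O | intermediate
3 | benzyl alcohol | OCc1ccccc1 | starting material
4 | 2-(benzyloxy)cyclohexane-1,3-dione | O=C1CCCC(=O)C1OCc1ccccc1 | intermediate
5 | 2-methylenepropane-1,3-diol | C=C(CO)CO | starting material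
6 | di-tert-butyl (2-methylenepropane-1,3-diyl) dicarbonate | C=C(COC(=O)OC(C)(C)C)COC(=O)OC(C)(C)C | intermediate
7 | 2-(benzyloxy)-2-{2-[(tert-butoxycarbonyloxy)methyl]prop-2-en-1-yl}cyclohexane-1,3-dione (achiral) | C=C(COC(=O)OC(C)(C)C)CC1(OCc2ccccc2)C(=O)CCCC1=O | intermediate
8 | (1S,5R)-1-(benzyloxy)-3-methylenebicyclo[3.3.1]nonane-8,9-dione | C=C1C[C@@]2(OCc3ccccc3)C(=O)[C@@H](C1)CCC2=O | intermediate
9 | 1-(benzyloxy)-3-methylene-8-(trimethylsilyloxy)bicyclo[3.3.1]non-7-en-9-one | C=C1C[C@@]2(OCc3ccccc3)C(=O)[C@@H](C1)CC=C2O[Si](C)(C)C | intermediate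
10 | 1-(benzyloxy)-3-methylenebicyclo[3.3.1]non-6-ene-8,9-dione | C=C1C[C@@]2(OCc3ccccc3)C(=O)[C@@H](C1)C=CC2=O | intermediate
11 | 1-(benzyloxy)-6,7-exo-epoxy-3-methylenebicyclo[3.3.1]nonane-8,9-dione | C=C1C[C@@]2(OCc3ccccc3)C(=O)[C@@H](C1)[C@@H]4O[C@@H]4C2=O | intermediate
12 | C8 hydrazone of 11 | C=C1C[C@@]2(OCc3ccccc3)C(=O)[C@@H](C1)[C@@H]4O[C@@H]4C2=NN | intermediate
13 | 1-(benzyloxy)-6-exo-hydroxy-3-methylenebicyclo[3.3.1]non-7-en-9-one | C=C1C[C@@]2(OCc3ccccc3)C(=O)[C@@H](C1)[C@H](O)C=C2 | intermediate
14 | 1-(benzyloxy)-6-exo-methoxy-3-methylenebicyclo[3.3.1]non-7-en-9-one | C=C1C[C@@]2(OCc3ccccc3)C(=O)[C@@H](C1)[C@H](OC)C=C2 | intermediate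
15 | 1-(benzyloxy)-3-exo-hydroxy-3-endo-(hydroxymethyl)-6-exo-methoxybicyclo[3.3.1]non-7-en-9-one | OC[C@]1(O)C[C@@]2(OCc3ccccc3)C(=O)[C@@H](C1)[C@H](OC)C=C2 | intermediate
16 | 1-(benzyloxy)-6-exo-methoxybicyclo[3.3.1]non-7-ene-3,9-dione | O=C1C[C@@]2(OCc3ccccc3)C(=O)[C@@H](C1)[C@H](OC)C=C2 | intermediate
17 | 1-(benzyloxy)-4-exo-hydroxy-6-exo-methoxybicyclo[3.3.1]non-7-ene-3,9-dione | O=C1C[C@@]2(OCc3ccccc3)C(=O)[C@@H]([C@H]1O)[C@H](OC)C=C2 | intermediate
18 | 1,4-exo-bis(benzyloxy)-6-exo-methoxybicyclo[3.3.1]non-7-ene-3,9-dione | O=C1C[C@@]2(OCc3ccccc3)C(=O)[C@@H]([C@H]1OCc4ccccc4)[C@H](OC)C=C2 | intermediate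
19 | 1,4-exo-bis(benzyloxy)-3-endo-hydroxy-6-exo-methoxybicyclo[3.3.1]non-7-en-9-one | O[C@@H]1C[C@@]2(OCc3ccccc3)C(=O)[C@@H]([C@H]1OCc4ccccc4)[C@H](OC)C=C2 | intermediate
20 | 3-endo trifluoromethanesulfonate of 19 | FC(F)(F)S(=O)(=O)O[C@@H]1C[C@@]2(OCc3ccccc3)C(=O)[C@@H]([C@H]1OCc4ccccc4)[C@H](OC)C=C2 | intermediate
21 | 3-exo-azido-1,4-exo-bis(benzyloxy)-6-exo-methoxybicyclo[3.3.1]non-7-en-9-one | [N-]=[N+]=N[C@H]1C[C@@]2(OCc3ccccc3)C(=O)[C@@H]([C@H]1OCc4ccccc4)[C@H](OC)C=C2 | intermediate
22 | 3-exo-azido-1,4-exo-bis(benzyloxy)-7,8-exo-epoxy-6-exo-methoxybicyclo[3.3.1]nonan-9-one | [N-]=[N+]=N[C@H]1C[C@@]2(OCc3ccccc3)C(=O)[C@@H]([C@H]1OCc4ccccc4)[C@H](OC)[C@@H]5O[C@@H]52 | intermediate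
23 | 3-exo-amino-7,8-exo-epoxy-1,4-exo-dihydroxy-6-exo-methoxybicyclo[3.3.1]nonan-9-one | N[C@H]1C[C@@]2(O)C(=O)[C@@H]([C@H]1O)[C@H](OC)[C@@H]3O[C@@H]32 | intermediate
24 | (E)-dodec-2-enoic acid | CCCCCCCCC/C=C/C(=O)O | starting material
25 | O-[(E)-dodec-2-enoyl]isourea from EDCI | CCCCCCCCC/C=C/C(=O)OC(NCC)=NCCCN(C)C | intermediate
26 | benzotriazol-1-yl (E)-dodec-2-enoate | CCCCCCCCC/C=C/C(=O)On1nnc2ccccc12 | intermediate
27 | (E)-N-[(1S,3S,4R,5S,6S,7S,8S)-7,8-epoxy-1,4-dihydroxy-6-methoxy-9-oxobicyclo[3.3.1]nonan-3-yl]dodec-2-enamide | CCCCCCCCC/C=C/C(=O)N[C@H]1C[C@@]2(O)C(=O)[C@@H]([C@H]1O)[C@H](OC)[C@@H]1O[C@@H]12 | target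

Total step count: 16. Longest linear sequence: 15 (steps 1, 2 and 4–16; step 3 is a one-step branch).

Steps most likely to fail

1. Step 4. What may go wrong: weak discrimination between the two enantiotopic carbonyl arms, capture of the second allyl complex by unreacted dione instead of ring closure, or closure through the enolate oxygen.
Fallback (known chemistry; the enantio-determining event moves from C–C bond formation to a carbonyl reduction): it sets out from 4 and 6 and comes back at 8. With Pd(PPh3)4 in THF at 0 °C and 6 in excess, only the first allylation is run and 7 is isolated. Asymmetric transfer hydrogenation (RuCl(p-cymene)[(R,R)-TsDPEN], HCO2H–Et3N) is an established desymmetrisation of 2,2-disubstituted cyclic 1,3-diones, and it reduces one carbonyl group to the hydroxy ketone F1. TBSOTf/2,6-lutidine gives the silyl ether F2. Pd(PPh3)4 in THF at 40 °C closes the enolate of the one remaining ketone (C5) onto the allyl carbonate (intramolecular Tsuji–Trost allylation) to give the bicyclic silyl ether F3. Bu4NF/AcOH liberates the bicyclic alcohol F4, and DMP oxidation returns 8.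

2. Step 13. What may go wrong: E2 elimination toward C2, or sluggish substitution because the axial C4 benzyloxy group screens the exo trajectory; poor facial selectivity in step 12 would feed the same problem.
Fallback (both heteroatoms added in one syn addition instead of hydroxylation, reduction and inversion): it sets out from 16 and comes back at 23. Kinetic enolisation toward C4 (KN(SiMe3)2, PhNTf2, THF, −78 °C) gives the C3 enol triflate F5. Formate reduction (Pd(OAc)2, PPh3, HCO2H, Bu3N, DMF) gives the C3–C4 alkene F6. Osmium-catalysed Sharpless aminohydroxylation in its base-free form (K2OsO2(OH)4 cat., benzyl (4-chlorobenzoyloxy)carbamate, MeCN–H2O) adds N and O together from the exo face, with nitrogen at the less hindered C3. The deactivated C7=C8 alkene is left untouched, and the product is the benzyl carbamate F7. mCPBA gives the epoxy carbamate F8, and H2 with Pd(OH)2/C removes the Cbz and benzyl groups to return 23.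

3. Step 7. What may go wrong: competing condensation of hydrazine at C9, or C–C cleavage of the 1,3-dicarbonyl array by the nucleophiles of steps 6 and 7.
Fallback (no peroxide anion and no hydrazine): it sets out from 10 and comes back at 14. Copper-catalysed conjugate borylation (CuCl, Xantphos, NaOt-Bu, B2pin2, MeOH, THF) adds boron to C6 from the exo face to give the β-boryl ketone F9. NaBO3·4H2O oxidises the C–B bond with retention to the β-hydroxy ketone F10. Me3OBF4 with 1,8-bis(dimethylamino)naphthalene gives the β-methoxy ketone F11. KN(SiMe3)2/PhNTf2 at −78 °C gives the C8 enol triflate F12. Formate reduction (Pd(OAc)2, PPh3, HCO2H, Bu3N) then returns 14.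

Further compounds
F1 | step 4 | 2-(benzyloxy)-3-hydroxy-2-{2-[(tert-butoxycarbonyloxy)methyl]prop-2-en-1-yl}cyclohexan-1-one, OH cis to the allyl chain | C=C(COC(=O)OC(C)(C)C)C[C@@]1(OCc2ccccc2)C(=O)CCC[C@H]1O
F2 | step 4 | tert-butyldimethylsilyl ether of F1 | C=C(COC(=O)OC(C)(C)C)C[C@@]1(OCc2ccccc2)C(=O)CCC[C@H]1O[Si](C)(C)C(C)(C)C
F3 | step 4 | 1-(benzyloxy)-8-endo-(tert-butyldimethylsilyloxy)-3-methylenebicyclo[3.3.1]nonan-9-one | C=C1C[C@@]2(OCc3ccccc3)C(=O)[C@@H](C1)CC[C@H]2O[Si](C)(C)C(C)(C)C
F4 | step 4 | 1-(benzyloxy)-8-endo-hydroxy-3-methylenebicyclo[3.3.1]nonan-9-one | C=C1C[C@@]2(OCc3ccccc3)C(=O)[C@@H](C1)CC[C@H]2O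
F5 | step 13 | 1-(benzyloxy)-6-exo-methoxy-9-oxobicyclo[3.3.1]nona-3,7-dien-3-yl trifluoromethanesulfonate | C1C(OS(=O)(=O)C(F)(F)F)=C[C@H]2[C@H](OC)C=C[C@]1(OCc3ccccc3)C2=O
F6 | step 13 | 1-(benzyloxy)-6-exo-methoxybicyclo[3.3.1]nona-3,7-dien-9-one | C1C=C[C@H]2[C@H](OC)C=C[C@]1(OCc3ccccc3)C2=O
F7 | step 13 | benzyl N-[1-(benzyloxy)-4-exo-hydroxy-6-exo-methoxy-9-oxobicyclo[3.3.1]non-7-en-3-exo-yl]carbamate | O=C(OCc5ccccc5)N[C@H]1C[C@@]2(OCc3ccccc3)C(=O)[C@@H]([C@H]1O)[C@H](OC)C=C2
F8 | step 13 | 7,8-exo-epoxide of F7 | O=C(OCc5ccccc5)N[C@H]1C[C@@]2(OCc3ccccc3)C(=O)[C@@H]([C@H]1O)[C@H](OC)[C@@H]4O[C@@H]42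
F9 | step 7 | 1-(benzyloxy)-3-methylene-6-exo-(4,4,5,5-tetramethyl-1,3,2-dioxaborolan-2-yl)bicyclo[3.3.1]nonane-8,9-dione | C=C1C[C@@]2(OCc3ccccc3)C(=O)[C@@H](C1)[C@H](B4OC(C)(C)C(C)(C)O4)CC2=O
F10 | step 7 | 1-(benzyloxy)-6-exo-hydroxy-3-methylenebicyclo[3.3.1]nonane-8,9-dione | C=C1C[C@@]2(OCc3ccccc3)C(=O)[C@@H](C1)[C@H](O)CC2=O
F11 | step 7 | 1-(benzyloxy)-6-exo-methoxy-3-methylenebicyclo[3.3.1]nonane-8,9-dione | C=C1C[C@@]2(OCc3ccccc3)C(=O)[C@@H](C1)[C@H](OC)CC2=O
F12 | step 7 | 1-(benzyloxy)-6-exo-methoxy-3-methylene-9-oxobicyclo[3.3.1]non-7-en-8-yl trifluoromethanesulfonate | C=C1C[C@@]2(OCc3ccccc3)C(=O)[C@@H](C1)[C@H](OC)C=C2OS(=O)(=O)C(F)(F)F
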